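Everything rests on closing ring A across C3–C4 by an intramolecular nitrile oxide–alkene cycloaddition. The step exploits the O–C3–C4(C18)–C19–O array of ring A: a 2-isoxazoline spanning C3, C4 and C19 is a masked β-hydroxy ketone. In one operation it forms ring A, the C3–C4 bond, the C19–O bond and the quaternary C4 stereocentre. Its precursor is a monocyclic ring B ketone with an isopropenyl group on C5 and an oxime-ended three-carbon chain on C10. It comes from (−)-verbenone, whose bridge directs C10 and C9 before the cyclobutane is cleaved to unveil the isopropenyl group.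

Key step: step 8

Assumption: (1S,5S)-(−)-verbenone is bought in high enantiomeric purity; labdane numbering is used for all compounds (C17 = exocyclic CH2 on C8, C18 = methyl on C4, C19 = CH2O on C4, C20 = methyl on C10).

Step 1
Reactants: 1 (1S,5S)-(−)-verbenone; 2 benzyl 3-bromopropyl ether
Product: 4 (1S,4S,5S)-4-[3-(benzyloxy)propyl]-4,6,6-trimethylbicyclo[3.1.1]heptan-2-one (chain anti to the gem-dimethyl bridge), via trimethylsilyl enol ether 3 (not isolated)
Conditions: 2, Mg, THF, rt; then CuBr·SMe2 (0.2 equiv), Me3SiCl, 1, THF, −78 → −20 °C; 1 M HCl work-up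
Reagents that add atoms: benzyl 3-bromopropyl ether (2), BrCCCOCc1ccccc1
Why: Copper-catalysed, Me3SiCl-accelerated conjugate addition of the Grignard reagent should deliver the chain to C10 from the face away from the gem-dimethyl bridge, which sets C10 with its methyl group syn to the bridge; acid work-up hydrolyses the silyl enol ether.

Step 2
Reactants: 4 bicyclic ketone; 5 ethyl glyoxylate
Product: 8 ethyl 2-[(1S,4R,5R)-4-[3-(benzyloxy)propyl]-4,6,6-trimethyl-2-oxobicyclo[3.1.1]heptan-3-ylidene]acetate (C9=C11 geometry not defined), via aldol adduct 6 (not isolated), via mesylate 7 (not isolated)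
Conditions: LiN(iPr)2, THF, −78 °C; 5, −78 °C; MsCl, −78 → 0 °C; DBU, rt
Reagents that add atoms: ethyl glyoxylate (5), O=CC(=O)OCC
Why: Aldol condensation: the ketone can enolise only toward C9 (the other alpha carbon is a bridgehead), the enolate adds to the glyoxylate, and in-situ mesylation with E1cB elimination should give the C9=C11 alkylidene, whose geometry is irrelevant.

Step 3
Reactants: 8 alkylidene keto ester
Product: 9 ethyl 2-[(1S,3S,4R,5R)-4-(3-hydroxypropyl)-4,6,6-trimethyl-2-oxobicyclo[3.1.1]heptan-3-yl]acetate (CH2CO2Et syn to the gem-dimethyl bridge and cis to the C10 methyl)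
Conditions: H2 (1 atm), Pd/C (10 %), EtOH, rt
Reagents that add atoms: none
Why: Heterogeneous catalytic hydrogenation should add hydrogen to C9=C11 from the face anti to the gem-dimethyl bridge, which sets C9 with H9 anti and the CH2CO2Et arm syn to the bridge, and it hydrogenolyses the benzyl ether in the same operation.

Step 4
Reactants: 9 bicyclic keto ester alcohol
Product: 10 ethyl 2-[(1S,5R,6R)-2-acetoxy-6-(3-acetoxypropyl)-6-methyl-5-(prop-1-en-2-yl)cyclohex-2-en-1-yl]acetate
Conditions: Ac2O, BF3·OEt2 (0.5 equiv), Zn(OAc)2 (0.5 equiv), 0 °C → rt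
Reagents that add atoms: acetic anhydride, CC(=O)OC(C)=O
Why: Lewis acid-mediated cyclobutane fragmentation of a pinanone: heterolysis of the C7–C4 bond is driven by enol acetate formation at C8 and by the tertiary cation at C4, which should lose a methyl proton to give the isopropenyl group, while C5, C9 and C10 are untouched and the primary alcohol is acetylated.

Step 5
Reactants: 10 enol acetate
Product: 11 ethyl 2-[(1S,2R,3R)-2-(3-hydroxypropyl)-2-methyl-6-oxo-3-(prop-1-en-2-yl)cyclohexyl]acetate
Conditions: K2CO3 (0.2 equiv), EtOH, 0 °C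
Reagents that add atoms: none
Why: Base-catalysed transesterification cleaves the enol acetate and the primary acetate while ethanol keeps the ethyl ester, and short exposure at low temperature should leave C9 unchanged, as its all-equatorial arrangement is expected to be the more stable epimer.

Step 6
Reactants: 11 hydroxy keto ester
Product: 12 ethyl 2-[(1S,2R,3R)-2-methyl-6-oxo-2-(3-oxopropyl)-3-(prop-1-en-2-yl)cyclohexyl]acetate
Conditions: Dess–Martin periodinane, CH2Cl2, 0 °C → rt
Reagents that add atoms: none
Why: Dess–Martin oxidation converts the primary alcohol into the aldehyde under neutral conditions without touching the alkene or epimerising C9.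

Step 7
Reactants: 12 keto aldehyde
Product: 13 ethyl 2-[(1S,2R,3R)-2-[3-(hydroxyimino)propyl]-2-methyl-6-oxo-3-(prop-1-en-2-yl)cyclohexyl]acetate
Conditions: NH2OH·HCl (1.05 equiv), NaOAc, EtOH/H2O, 0 °C
Reagents that add atoms: hydroxylamine hydrochloride, Cl.NO
Why: Oxime condensation is much faster at the aldehyde than at the hindered C8 ketone, so one equivalent of hydroxylamine should give the aldoxime selectively.

Step 8
Reactants: 13 aldoxime
Product: 15 tricyclic 2-isoxazoline keto ester (4R,5S,9S,10R) with ring A fused across C3–C4 to the C3=N–O–C19 ring, via nitrile oxide 14 (not isolated)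
Conditions: aq. NaOCl, CH2Cl2, 0 °C → rt, 0.01 M, slow addition of 13
Reagents that add atoms: none
Why: Hypochlorite oxidises the aldoxime to the nitrile oxide 14, whose carbon (C3) adds to the internal carbon of the C5 isopropenyl group (C4) while its oxygen adds to the terminal carbon (C19) in a concerted, asynchronous [3+2] cycloaddition. The closest known reaction type is the intramolecular nitrile oxide–alkene cycloaddition onto a 1,1-disubstituted alkene, which gives a fused cyclohexane with an angular methyl group. Ring A is closed in the 6-exo mode by the C3–C4 bond (four-atom tether C2–C1–C10–C5, fused and not bridged), and the 2-isoxazoline ring is closed at the same time by the O–C19 bond. The new quaternary stereocentre C4 is controlled by the chair of ring B, on which the C5 isopropenyl group and the C10 chain are trans-diequatorial: in the chair-like tether the C4=C19 bond must lie antiperiplanar to C2–C3 (equatorial on the nascent ring A) to meet the nitrile oxide oxygen, which is also the rotamer that eclipses C4=C19 with C5–H, so C18 becomes axial on the face of the C10 methyl and C19 equatorial, as in the target. The step needs chemoselectivity (cycloaddition faster than furoxan dimerisation, secured by high dilution and by the absence of a second alkene because C8 is still a ketone) and facial selectivity at C4 (secured by the equatorial attachment of both reacting arms to ring B, which leaves only a twist-boat path to the C4 epimer).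

Step 9
Reactants: 15 isoxazoline keto ester
Product: 16 isoxazoline ester with exocyclic C8=C17 methylene (4R,5S,9R,10S)
Conditions: Ph3PCH3Br, KOtBu, THF, 0 °C → rt
Reagents that add atoms: methyltriphenylphosphonium bromide, C[P+](c1ccccc1)(c1ccccc1)c1ccccc1.[Br-]
Why: Wittig methylenation of the C8 ketone; the ethyl ester and the isoxazoline (no ring hydrogen alpha to C=N, so no base-induced ring opening) should survive the non-stabilised ylide, and C9 carries the equatorial side chain so that it should not be eroded.

Step 10
Reactants: 16 isoxazoline ester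
Product: 17 isoxazoline aldehyde (C12 aldehyde; 4R,5S,9R,10S)
Conditions: iBu2AlH (1.1 equiv), CH2Cl2, −78 °C; Rochelle salt work-up
Reagents that add atoms: none
Why: Partial reduction with iBu2AlH stops at the aluminium hemiacetal at −78 °C and should give the aldehyde on work-up, with the isoxazoline C=N inert at this temperature.

Step 11
Reactants: 17 isoxazoline aldehyde; 18 1,1,1,3,3,3-hexafluoropropan-2-yl acrylate
Product: 19 (12R)-hexafluoroisopropyl 2-(1-hydroxyalkyl)acrylate (4R,5S,9R,10S,12R)
Conditions: 18, β-isocupreidine (0.1 equiv), DMF, −55 °C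
Reagents that add atoms: 1,1,1,3,3,3-hexafluoropropan-2-yl acrylate (18), C=CC(=O)OC(C(F)(F)F)C(F)(F)F
Why: Asymmetric Morita–Baylis–Hillman reaction: the cinchona-derived catalyst with the activated fluorinated acrylate should set C12 as (R) under catalyst control, because the resident stereocentres are remote from the aldehyde.

Step 12
Reactants: 19 hexafluoroisopropyl ester; 20 allyl alcohol
Product: 21 (12R)-allyl 2-(1-hydroxyalkyl)acrylate (4R,5S,9R,10S,12R)
Conditions: 20 (solvent), Et3N (0.2 equiv), rt
Reagents that add atoms: allyl alcohol (20), C=CCO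
Why: Amine-catalysed transesterification of the activated hexafluoroisopropyl ester should install the allyl ester needed for ring closure without affecting C12.

Step 13
Reactants: 21 allyl ester
Product: 22 isoxazoline butenolide (4R,5S,9R,10S,12R)
Conditions: second-generation Grubbs catalyst (H2IMes)(PCy3)Cl2Ru=CHPh (5 mol %), CH2Cl2, 40 °C, 0.005 M
Reagents that add atoms: none
Why: Ring-closing metathesis between the acrylate methylene and the allyl group should form the five-membered butenolide (C13=C14), while the hindered exocyclic C8 methylene cannot reach either alkene in a strain-free ring.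

Step 14
Reactants: 22 isoxazoline butenolide
Product: 23 3-oxo-19-hydroxy compound (4S,5S,9R,10S,12R)
Conditions: Mo(CO)6 (1 equiv), MeCN/H2O 15:1, 80 °C
Reagents that add atoms: water, O
Why: Reductive N–O cleavage with Mo(CO)6 and hydrolysis of the resulting β-hydroxy imine should unveil the C3 ketone and the C19 alcohol without reducing the alkenes or the butenolide.

Step 15
Reactants: 23 β-hydroxy ketone
Product: 24 target, (3R,4S,5S,9R,10S,12R)-3,12,19-trihydroxy-labda-8(17),13-dien-16,15-olide
Conditions: NaBH4, CeCl3·7H2O, MeOH, −78 °C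
Reagents that add atoms: none
Why: Luche reduction: hydride should add to the C3 ketone along the axial trajectory, on the face opposite the axial C18 and C20 methyl groups, to give the equatorial (3R) alcohol, while the butenolide is not reduced at this temperature.

Compound list
1 | (1S,5S)-(−)-verbenone | CC1=CC(=O)[C@H]2C[C@@H]1C2(C)C | starting material
2 | benzyl 3-bromopropyl ether | BrCCCOCc1ccccc1 | starting material
3 | trimethylsilyl enol ether of 4 (C8–OSiMe3, C8=C9) | C[Si](C)(C)OC=1[C@H]2C[C@H](C2(C)C)[C@@](C)(CCCOCc3ccccc3)C=1 | intermediate (not isolated)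
4 | (1S,4S,5S)-4-[3-(benzyloxy)propyl]-4,6,6-trimethylbicyclo[3.1.1]heptan-2-one | O=C1[C@H]2C[C@H](C2(C)C)[C@@](C)(CCCOCc3ccccc3)C1 | intermediate
5 | ethyl glyoxylate | O=CC(=O)OCC | starting material
6 | aldol adduct of 4 and 5 (C9–CH(OH)CO2Et, mixture at C9 and C11) | O=C1[C@H]2C[C@H](C2(C)C)[C@@](C)(CCCOCc3ccccc3)C1C(O)C(=O)OCC | intermediate (not isolated)
7 | mesylate of 6 | O=C1[C@H]2C[C@H](C2(C)C)[C@@](C)(CCCOCc3ccccc3)C1C(OS(C)(=O)=O)C(=O)OCC | intermediate (not isolated)
8 | ethyl 2-[(1S,4R,5R)-4-[3-(benzyloxy)propyl]-4,6,6-trimethyl-2-oxobicyclo[3.1.1]heptan-3-ylidene]acetate | O=C1[C@H]2C[C@H](C2(C)C)[C@@](C)(CCCOCc3ccccc3)C1=CC(=O)OCC | intermediate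
9 | ethyl 2-[(1S,3S,4R,5R)-4-(3-hydroxypropyl)-4,6,6-trimethyl-2-oxobicyclo[3.1.1]heptan-3-yl]acetate | O=C1[C@H]2C[C@H](C2(C)C)[C@@](C)(CCCO)[C@@H]1CC(=O)OCC | intermediate
10 | ethyl 2-[(1S,5R,6R)-2-acetoxy-6-(3-acetoxypropyl)-6-methyl-5-(prop-1-en-2-yl)cyclohex-2-en-1-yl]acetate | CC(=O)OC1=CC[C@H](C(C)=C)[C@@](C)(CCCOC(C)=O)[C@@H]1CC(=O)OCC | intermediate
11 | ethyl 2-[(1S,2R,3R)-2-(3-hydroxypropyl)-2-methyl-6-oxo-3-(prop-1-en-2-yl)cyclohexyl]acetate | O=C1CC[C@H](C(C)=C)[C@@](C)(CCCO)[C@@H]1CC(=O)OCC | intermediate
12 | ethyl 2-[(1S,2R,3R)-2-methyl-6-oxo-2-(3-oxopropyl)-3-(prop-1-en-2-yl)cyclohexyl]acetate | O=C1CC[C@H](C(C)=C)[C@@](C)(CCC=O)[C@@H]1CC(=O)OCC | intermediate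
13 | ethyl 2-[(1S,2R,3R)-2-[3-(hydroxyimino)propyl]-2-methyl-6-oxo-3-(prop-1-en-2-yl)cyclohexyl]acetate (oxime geometry not defined) | O=C1CC[C@H](C(C)=C)[C@@](C)(CCC=NO)[C@@H]1CC(=O)OCC | intermediate
14 | nitrile oxide derived from 13 (C3≡N–O) | O=C1CC[C@H](C(C)=C)[C@@](C)(CCC#[N+][O-])[C@@H]1CC(=O)OCC | intermediate (not isolated)
15 | tricyclic isoxazoline keto ester, (4R,5S,9S,10R): C3=N–O–C19 ring on C3/C4, C8 ketone, C9 CH2CO2Et | O=C1CC[C@@H]2[C@@]3(C)CON=C3CC[C@@]2(C)[C@@H]1CC(=O)OCC | intermediate
16 | isoxazoline ester with C8=C17 methylene, (4R,5S,9R,10S) | C=C1CC[C@@H]2[C@@]3(C)CON=C3CC[C@@]2(C)[C@@H]1CC(=O)OCC | intermediate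
17 | isoxazoline C12 aldehyde, (4R,5S,9R,10S) | C=C1CC[C@@H]2[C@@]3(C)CON=C3CC[C@@]2(C)[C@@H]1CC=O | intermediate
18 | 1,1,1,3,3,3-hexafluoropropan-2-yl acrylate | C=CC(=O)OC(C(F)(F)F)C(F)(F)F | starting material
19 | (12R)-hexafluoroisopropyl acrylate adduct, (4R,5S,9R,10S,12R) | C=C1CC[C@@H]2[C@@]3(C)CON=C3CC[C@@]2(C)[C@@H]1C[C@@H](O)C(=C)C(=O)OC(C(F)(F)F)C(F)(F)F | intermediate
20 | allyl alcohol | C=CCO | starting material
21 | (12R)-allyl acrylate adduct, (4R,5S,9R,10S,12R) | C=C1CC[C@@H]2[C@@]3(C)CON=C3CC[C@@]2(C)[C@@H]1C[C@@H](O)C(=C)C(=O)OCC=C | intermediate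
22 | isoxazoline butenolide, (4R,5S,9R,10S,12R) | C=C1CC[C@@H]2[C@@]3(C)CON=C3CC[C@@]2(C)[C@@H]1C[C@@H](O)C1=CCOC1=O | intermediate
23 | 3-oxo-12,19-dihydroxy butenolide, (4S,5S,9R,10S,12R) | C=C1CC[C@@H]2[C@@](C)(CO)C(=O)CC[C@@]2(C)[C@@H]1C[C@@H](O)C1=CCOC1=O | intermediate
24 | target, (3R,4S,5S,9R,10S,12R)-3,12,19-trihydroxy-labda-8(17),13-dien-16,15-olide | C=C1CC[C@@H]2[C@@](C)(CO)[C@H](O)CC[C@@]2(C)[C@@H]1C[C@@H](O)C1=CCOC1=O | target

Total step count: 15. Longest linear sequence: 15 steps (from 1).

Steps most likely to fail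

Step 4. The tertiary cation released by the cyclobutane fragmentation may be captured by acetate or may lose the ring proton at C5 instead of a methyl proton, and Lewis-acid enolisation toward C9 may erode that centre. Fallback: from 9, the cyclobutane is opened with dilute aqueous H2SO4 in THF so that water traps the cation and gives the ring-opened hydroxy ketone F1, which carries a tertiary alcohol at C4 beside the primary alcohol. Dess–Martin periodinane then oxidises only the primary alcohol to the aldehyde F2. Burgess reagent removes the tertiary hydroxyl by syn-elimination toward a methyl group, and the sequence returns to the route at 12.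

Step 8. Dimerisation of the nitrile oxide to the furoxan, or its interception by hypochlorite, may outpace the slow attack on the fully substituted alkene carbon, and facial control at C4 may erode. Fallback: from 13, no oxidant is used. Heating in toluene (sealed tube, 160 °C) lets the oxime react through its NH-nitrone tautomer in an intramolecular oxime–olefin cycloaddition, which forms the same C3–C4 bond and gives the N-unsubstituted isoxazolidine F3. N-Chlorosuccinimide converts it into the N-chloroisoxazolidine F4, and DBU eliminates HCl toward C3 to return to the route at 15.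

Step 11. Addition of the hindered, β-branched aldehyde to the acrylate may be slow and low-yielding, with dioxanone formation and loss of enantiocontrol at C12. Fallback: from 17, aldol addition of the lithium enolate of 3-(phenylselanyl)dihydrofuran-2(3H)-one (LiN(iPr)2, THF, −78 °C) gives the selenide F5 as a mixture at C12. H2O2 oxidation and selenoxide syn-elimination away from the carbinol give the hydroxy butenolide F6 as both C12 epimers. Dess–Martin oxidation gives the acyl butenolide F7, and CBS reduction ((S)-2-methyl-CBS-oxazaborolidine, catecholborane, −78 °C) sets (12R) under reagent control and returns to the route at 22.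

Further compounds
F1 | step 4 | ethyl 2-[2-(3-hydroxypropyl)-3-(2-hydroxypropan-2-yl)-2-methyl-6-oxocyclohexyl]acetate (ring configuration as in 11) | O=C1CC[C@H](C(C)(C)O)[C@@](C)(CCCO)[C@@H]1CC(=O)OCC
F2 | step 4 | ethyl 2-[3-(2-hydroxypropan-2-yl)-2-methyl-6-oxo-2-(3-oxopropyl)cyclohexyl]acetate (ring configuration as in 11) | O=C1CC[C@H](C(C)(C)O)[C@@](C)(CCC=O)[C@@H]1CC(=O)OCC
F3 | step 8 | N-unsubstituted isoxazolidine (C3–N(H)–O–C19 ring, C3 configuration not defined, other centres as in 15) | O=C1CC[C@@H]2[C@@]3(C)CONC3CC[C@@]2(C)[C@@H]1CC(=O)OCC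
F4 | step 8 | N-chloroisoxazolidine derived from F3 | O=C1CC[C@@H]2[C@@]3(C)CON(Cl)C3CC[C@@]2(C)[C@@H]1CC(=O)OCC
F5 | step 11 | 3-(phenylselanyl)lactone aldol adduct of 17 (mixture at C12 and C13) | C=C1CC[C@@H]2[C@@]3(C)CON=C3CC[C@@]2(C)[C@@H]1CC(O)C1([Se]c4ccccc4)CCOC1=O
F6 | step 11 | isoxazoline hydroxy butenolide, both C12 epimers | C=C1CC[C@@H]2[C@@]3(C)CON=C3CC[C@@]2(C)[C@@H]1CC(O)C1=CCOC1=O
F7 | step 11 | isoxazoline 12-oxo (acyl) butenolide | C=C1CC[C@@H]2[C@@]3(C)CON=C3CC[C@@]2(C)[C@@H]1CC(=O)C1=CCOC1=O
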